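**Retrosynthetic overview**

1. The C15 stereocentre comes last, by asymmetric hydrogenation of an α-methylene lactone. Lactone ring D is closed just before that by carbonylative C16–O bond formation from a vinyl triflate and the C3 hydroxyl. The C11 ester carbinol comes from a C11 ketone, MeMgBr and butanoic anhydride.
2. Oxonene ring C is closed by ring-closing metathesis (C6=C7) on an oxolane-fused cyclohexanone.
3. Rings B (oxolane) and A (cyclohexanone) form together in an intramolecular Diels–Alder reaction. The diene is a 2-siloxydiene (C10–C13), the dienophile an unsaturated Weinreb amide (C1=C14), and the tether is the C9–O–C2 ether.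
4. Key disconnection: the C2–O bond of that ether. It is made by a stereoretentive palladium/boron-mediated opening of a vinyl epoxide by a secondary alcohol, which also joins the two fragments.
5. Fragments: an epoxy enamide from geraniol (Sharpless epoxidation sets C2 and C3) and a hydroxy enone from (S)-epichlorohydrin (sets C9). Ring order: B and A together, then C, then D.

Assumption: the SMILES is taken as the absolute configuration (1S,2S,3S,9S,10R,11R,14R,15R, 6Z in eunicellane numbering, which is used throughout). Ring A = C1, C10–C14; ring B = C1, C2, O, C9, C10; ring C = O, C2–C9; ring D = C1, C2, C3, O, C16, C15, C14. Methyls: C17 on C15, C18 on C3, C19 on C7, C20 on C11. β = the face of H1 and H10; α = the face of the C11–O bond.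

**Step 1**
Reactants: 1 geraniol
Product: 2 (2S,3S)-2,3-epoxygeraniol
Conditions: Ti(OiPr)4 (5 mol%), L-(+)-diethyl tartrate (6 mol%), t-BuOOH, 4 Å molecular sieves, CH2Cl2, −20 °C
Reagents that add atoms: tert-butyl hydroperoxide, CC(C)(C)OO
Why: Sharpless asymmetric epoxidation of the allylic alcohol; the L-tartrate catalyst delivers oxygen to one face of the E-alkene, setting both C–O stereocentres (C2 and C3) with the relative configuration needed in the target.

**Step 2**
Reactants: 2 (2S,3S)-2,3-epoxygeraniol
Product: 3 (2R,3S)-epoxygeranial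
Conditions: TEMPO (10 mol%), PhI(OAc)2, CH2Cl2, rt; used crude
Reagents that add atoms: none
Why: TEMPO/iodobenzene diacetate oxidation of a primary alcohol is neutral, so the epoxide and the α-epoxy stereocentre survive (descriptor changes by priority only).

**Step 3**
Reactants: 3 (2R,3S)-epoxygeranial
Product: 4 (2E)-N-methoxy-N-methyl-3-[(2S,3S)-3-methyl-3-(4-methylpent-3-en-1-yl)oxiran-2-yl]prop-2-enamide
Conditions: Ph3P=CHC(O)N(OMe)Me, CH2Cl2, rt
Reagents that add atoms: N-methoxy-N-methyl-2-(triphenylphosphoranylidene)acetamide, CON(C)C(=O)C=P(c1ccccc1)(c1ccccc1)c1ccccc1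
Why: Wittig olefination with a stabilised, non-basic ylide gives the E-enamide (C1=C14) without epimerising C2; the amide has no enolisable position and later serves as a latent methyl ketone.

**Step 4**
Reactants: 5 (S)-epichlorohydrin
Product: 7 (2S)-2-(2-methylprop-2-en-1-yl)oxirane, via chlorohydrin alkoxide 6 (not isolated)
Conditions: isopropenylmagnesium bromide, CuI (5 mol%), THF, −40 °C; then powdered NaOH, Et2O, rt
Reagents that add atoms: isopropenylmagnesium bromide, CC(=C)[Mg]Br
Why: Copper-catalysed Grignard opening of the epoxide at its CH2 terminus, then Williamson ring closure onto the CH2Cl carbon; the C–O bond at the stereocentre (future C9) is never broken, so configuration is kept.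

**Step 5**
Reactants: 7 (2S)-2-(2-methylprop-2-en-1-yl)oxirane
Product: 9 (5S)-5-hydroxy-7-methylocta-1,7-dien-3-one, via allenyl ether alkoxide 8 (not isolated)
Conditions: methoxyallene, n-BuLi, THF, −40 °C; then 7, −40 °C to rt; then 0.5 M HCl, THF, 0 °C, short contact; used directly
Reagents that add atoms: methoxyallene, COC=C=C; water, O
Why: 1-Lithio-1-methoxyallene acts as an acryloyl anion equivalent and opens the terminal epoxide at CH2 (SN2), and mild acid hydrolysis of the allenyl enol ether releases the vinyl ketone; C9 is untouched.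

**Step 6**
Reactants: 4 epoxy enamide; 9 (5S)-5-hydroxy-7-methylocta-1,7-dien-3-one (1.2 equiv)
Product: 10 (2E,4S,5S)-5-hydroxy-N-methoxy-N,5,9-trimethyl-4-{[(4S)-2-methyl-6-oxoocta-1,7-dien-4-yl]oxy}deca-2,8-dienamide
Conditions: Pd2(dba)3·CHCl3 (2.5 mol%), P(OiPr)3 (20 mol%), BEt3 (15 mol%), THF, 0 °C to rt
Reagents that add atoms: none
Why: Proposed new method: zerovalent palladium opens the vinyl epoxide with inversion to a π-allyl complex whose tertiary C3 alkoxide binds BEt3; the resulting borate carries alcohol 9 to the adjacent allyl terminus C2 on the face opposite palladium, so the key C2–O bond forms with net retention (double inversion), at the γ-carbon only, and frees the C3 hydroxyl. The closest known reaction type is the boron-assisted palladium-catalysed 1,2-alkoxylation of vinyl epoxides and of γ,δ-epoxy enoates with simple alcohols or trialkyl borates; it has not been shown for a functionalised secondary alcohol as fragment partner, a trisubstituted epoxide or an unsaturated Weinreb amide.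

**Step 7**
Reactants: 10 ether-linked triene
Product: 13 triethylsilyl-protected A/B-ring ketone, via bis-silylated siloxydiene 11 (not isolated), via silyl enol ether cycloadduct 12 (not isolated)
Conditions: Et3SiOTf (2.4 equiv), Et3N, CH2Cl2, −78 to 0 °C; solvent switch to PhMe, 110 °C; then K2CO3 (cat.), MeOH, 0 °C
Reagents that add atoms: triethylsilyl trifluoromethanesulfonate, CC[Si](CC)(CC)OS(=O)(=O)C(F)(F)F
Why: Soft enolisation gives the (Z)-2-siloxydiene and protects O3, and a type 1 intramolecular Diels–Alder reaction (formal double Michael, diene terminus C10 to the β-carbon C1) closes rings B and A at once; with H2 and H9 eclipsing their double bonds (allylic 1,3-strain) and the bulky C3 and C8 groups turned away from the forming bonds, only the cis-fused transition state suits both stereocentres, giving H1/H10 β and, through the E-dienophile, the C14 amide trans to C2, while C10 and C14 stay epimerisable to this arrangement under the K2CO3/MeOH work-up.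

**Step 8**
Reactants: 13 triethylsilyl-protected A/B-ring ketone
Product: 14 tricyclic oxonene ketone
Conditions: second-generation Hoveyda–Grubbs catalyst (10 mol%), PhMe, 80 °C, 2 mM
Reagents that add atoms: none
Why: Ring-closing metathesis between the prenyl-type alkene and the methallyl group, both held on the β-face of ring B, closes the nine-membered ring C with loss of isobutene; the ring size enforces the Z trisubstituted C6=C7 alkene.

**Step 9**
Reactants: 14 tricyclic oxonene ketone
Product: 16 C11 butanoate methyl ketone, via bis-bromomagnesium adduct 15 (not isolated)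
Conditions: MeMgBr (4 equiv), LaCl3·2LiCl (30 mol%), THF, −78 to 0 °C; then butanoic anhydride (6 equiv), 0 °C to rt; aqueous NH4Cl
Reagents that add atoms: methylmagnesium bromide, C[Mg]Br; butanoic anhydride, CCCC(=O)OC(=O)CCC
Why: Grignard 1,2-addition to the C11 ketone occurs from the convex β-face, anti to the axial C9 substituent on C10, giving β-methyl and α-oxygen as in the target; the same reagent turns the Weinreb amide into its stable chelate (methyl ketone on work-up), and the tertiary magnesium alkoxide is acylated in situ, which avoids a separate esterification of a hindered tertiary alcohol.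

**Step 10**
Reactants: 16 C11 butanoate methyl ketone
Product: 18 vinyl triflate alcohol, via silyl-protected vinyl triflate 17 (not isolated)
Conditions: KN(SiMe3)2 (1.1 equiv), PhNTf2, THF, −78 °C; then HF·pyridine, THF/pyridine, 0 °C to rt
Reagents that add atoms: N-phenylbis(trifluoromethanesulfonimide), O=S(=O)(N(c1ccccc1)S(=O)(=O)C(F)(F)F)C(F)(F)F
Why: Kinetic deprotonation of the methyl ketone on the CH3 side and O-triflation give the 1,1-disubstituted enol triflate without touching C14 or the less acidic ester, and fluoride then removes the tertiary silyl ether to free O3.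

**Step 11**
Reactants: 18 vinyl triflate alcohol
Product: 19 α-methylene lactone (tetracycle, ring D closed)
Conditions: Pd(OAc)2 (10 mol%), Xantphos (12 mol%), CO (1 atm), Et3N, DMAP (20 mol%), MeCN, 65 °C
Reagents that add atoms: carbon monoxide, [C-]#[O+]
Why: Palladium-catalysed carbonylative lactonisation: oxidative addition of the vinyl triflate to zerovalent palladium, CO insertion, and capture of the acyl–palladium by the C3 hydroxyl, which the trans-diequatorial C14/C1 substituents hold within reach; CO supplies C16 and the ring D C–O bond is formed.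

**Step 12**
Reactants: 19 α-methylene lactone
Product: 20 target compound CNP0294597.2
Conditions: Ru(OAc)2[(S)-BINAP] (5 mol%), H2 (50 atm), MeOH/CH2Cl2, 40 °C
Reagents that add atoms: none
Why: Ru–BINAP asymmetric hydrogenation of the conjugated exocyclic alkene; the (S)-ligand is taken as the enantiomer that gives (R)-α-methyl lactones from α-methylene lactones (sense assigned by analogy, so the (R)-ligand is the immediate alternative), so C15 is set by the catalyst and the unfunctionalised trisubstituted C6=C7 alkene is left alone.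

**Compound list**

1 | geraniol, (2E)-3,7-dimethylocta-2,6-dien-1-ol | CC(C)=CCC/C(C)=C/CO | starting material
2 | (2S,3S)-2,3-epoxygeraniol, [(2S,3S)-3-methyl-3-(4-methylpent-3-en-1-yl)oxiran-2-yl]methanol | OC[C@@H]1O[C@@]1(C)CCC=C(C)C | intermediate
3 | (2R,3S)-epoxygeranial, (2R,3S)-3-methyl-3-(4-methylpent-3-en-1-yl)oxirane-2-carbaldehyde | O=C[C@@H]1O[C@@]1(C)CCC=C(C)C | intermediate
4 | (2E)-N-methoxy-N-methyl-3-[(2S,3S)-3-methyl-3-(4-methylpent-3-en-1-yl)oxiran-2-yl]prop-2-enamide | CON(C)C(=O)/C=C/[C@@H]1O[C@@]1(C)CCC=C(C)C | intermediate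
5 | (S)-epichlorohydrin, (2S)-2-(chloromethyl)oxirane | ClC[C@@H]1CO1 | starting material
6 | (2S)-1-chloro-4-methylpent-4-en-2-ol, present as its bromomagnesium alkoxide | C=C(C)C[C@H](O)CCl | intermediate
7 | (2S)-2-(2-methylprop-2-en-1-yl)oxirane | C=C(C)C[C@H]1CO1 | intermediate
8 | (5S)-3-methoxy-7-methylocta-1,2,7-trien-5-ol, present as its lithium alkoxide | COC(=C=C)C[C@H](CC(C)=C)O | intermediate
9 | (5S)-5-hydroxy-7-methylocta-1,7-dien-3-one | C=CC(=O)C[C@H](CC(C)=C)O | intermediate
10 | (2E,4S,5S)-5-hydroxy-N-methoxy-N,5,9-trimethyl-4-{[(4S)-2-methyl-6-oxoocta-1,7-dien-4-yl]oxy}deca-2,8-dienamide (C9–O–C2 ether; C3–OH free) | C=CC(=O)C[C@H](CC(C)=C)O[C@@H](/C=C/C(=O)N(C)OC)[C@@](C)(O)CCC=C(C)C | intermediate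
11 | bis(triethylsilyl) derivative of 10: C3–OSiEt3 and (Z)-C10=C11(OSiEt3)–C12=C13 siloxydiene | C=C/C(O[Si](CC)(CC)CC)=C/[C@H](CC(C)=C)O[C@@H](/C=C/C(=O)N(C)OC)[C@@](C)(O[Si](CC)(CC)CC)CCC=C(C)C | intermediate
12 | Diels–Alder adduct: cis-fused rings A/B with C11(OSiEt3)=C12 enol ether, 14β-C(O)N(OMe)Me, 9β-methallyl, C3–OSiEt3; stereocentres C1, C2, C3, C9, C10, C14 as in the target | CC[Si](CC)(CC)OC1=CC[C@@H](C(=O)N(C)OC)[C@H]3[C@@H]1[C@H](CC(C)=C)O[C@@H]3[C@@](C)(O[Si](CC)(CC)CC)CCC=C(C)C | intermediate
13 | A/B-ring ketone: cis-fused octahydroisobenzofuran-4-one (C11=O) with 14β-C(O)N(OMe)Me, 9β-(2-methylprop-2-enyl), 2β-[(2S)-6-methyl-2-(triethylsilyloxy)hept-5-en-2-yl]; H1, H10 β; H2, H9, H14 α | O=C1CC[C@@H](C(=O)N(C)OC)[C@H]3[C@@H]1[C@H](CC(C)=C)O[C@@H]3[C@@](C)(O[Si](CC)(CC)CC)CCC=C(C)C | intermediate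
14 | tricyclic oxonene ketone: rings A, B, C with (6Z)-C6=C7, C11=O, 14β-C(O)N(OMe)Me, C3–OSiEt3; stereocentres as in the target | O=C1CC[C@@H](C(=O)N(C)OC)[C@H]3[C@@H]1[C@@H]1C/C(C)=C\CC[C@](C)(O[Si](CC)(CC)CC)[C@H]3O1 | intermediate
15 | bis(bromomagnesium) adduct of 14: C11 tertiary alkoxide (β-methyl) and C15 tetrahedral N-methoxy-N-methyl hemiaminal alkoxide | Br[Mg]O[C@]1(C)CC[C@@H](C(C)(O[Mg]Br)N(C)OC)[C@H]3[C@@H]1[C@@H]1C/C(C)=C\CC[C@](C)(O[Si](CC)(CC)CC)[C@H]3O1 | intermediate
16 | C11 butanoate methyl ketone: 11α-butanoyloxy-11β-methyl, 14β-acetyl, C3–OSiEt3, rings A, B, C | CCCC(=O)O[C@]1(C)CC[C@@H](C(C)=O)[C@H]3[C@@H]1[C@@H]1C/C(C)=C\CC[C@](C)(O[Si](CC)(CC)CC)[C@H]3O1 | intermediate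
17 | silyl-protected vinyl triflate: 14β-[1-(trifluoromethylsulfonyloxy)ethenyl], C3–OSiEt3 | CCCC(=O)O[C@]1(C)CC[C@@H](C(=C)OS(=O)(=O)C(F)(F)F)[C@H]3[C@@H]1[C@@H]1C/C(C)=C\CC[C@](C)(O[Si](CC)(CC)CC)[C@H]3O1 | intermediate
18 | vinyl triflate alcohol: 14β-[1-(trifluoromethylsulfonyloxy)ethenyl], C3–OH free | CCCC(=O)O[C@]1(C)CC[C@@H](C(=C)OS(=O)(=O)C(F)(F)F)[C@H]3[C@@H]1[C@@H]1C/C(C)=C\CC[C@](C)(O)[C@H]3O1 | intermediate
19 | α-methylene lactone: target skeleton with C15=CH2 in place of C15H(CH3) | CCCC(=O)O[C@]1(C)CC[C@@H]2[C@H]3[C@@H]1[C@@H]1C/C(C)=C\CC[C@](C)(OC(=O)C2=C)[C@H]3O1 | intermediate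
20 | CNP0294597.2 | CCCC(=O)O[C@]1(C)CC[C@@H]2[C@H]3[C@@H]1[C@@H]1C/C(C)=C\CC[C@](C)(OC(=O)[C@@H]2C)[C@H]3O1 | target

**Step count**

Total: 12 steps. Longest linear sequence: 10 steps (1 → 2 → 3 → 4 → 10 → 13 → 14 → 16 → 18 → 19 → 20); the second branch (5 → 7 → 9) is 2 steps.

**Three steps most likely to fail, with fallbacks**

Step 6 (the proposed new etherification). The risks are poor delivery of a hindered secondary alcohol from boron, attack at C14, and phosphine-induced oligomerisation or oxa-Michael cyclisation of the vinyl ketone in 9. The fallback uses known chemistry; it sets out from 4 and comes back at 10. Palladium-catalysed CO2 fixation on the vinyl epoxide (Pd(PPh3)4, CO2, THF; known to proceed with retention) gives the cyclic carbonate F1. Methanolysis (K2CO3, MeOH) gives the syn-diol F2, and Me3SiCl/imidazole gives the bis(trimethylsilyl) ether F3. A Me3SiOTf-catalysed three-component Mukaiyama-type etherification of F3 with 3-methylbut-3-enal and 2-(trimethylsilyloxy)buta-1,3-diene (CH2Cl2, −78 °C) then forms the C2–O–C9 ether and the C9–C10 bond. In that step the less hindered secondary silyl ether and the aldehyde form an oxocarbenium ion, which the siloxydiene terminus attacks. Acidic work-up removes the tertiary silyl group and gives 10 together with its C9 epimer F4, which is removed by chromatography. C9 is not controlled here, which is the price of the fallback.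

Step 7 (intramolecular Diels–Alder). The unsaturated Weinreb amide is a weak dienophile and the siloxydiene may decompose before it reacts. The fallback sets out from 10 and comes back at 13, and replaces the pericyclic step by an anionic double Michael annulation. LiN(SiMe3)2 (2.2 equiv, THF, −78 to −20 °C) forms the C3 alkoxide and the C10 enolate. The enolate adds 5-exo to C1, and the resulting amide enolate closes ring A by 6-endo addition to the vinyl ketone, giving the hydroxy ketone F5. F5 is then silylated (Et3SiOTf, 2,6-lutidine, CH2Cl2, −78 °C) to 13. The same substituent arguments apply, and C10 equilibrates to the cis ring fusion.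

Step 11 (seven-membered carbonylative lactonisation by a tertiary alcohol). The acyl–palladium may not be captured by the hindered hydroxyl. The fallback sets out from 18 and comes back at 19, and separates carbonylation from ring closure. Methoxycarbonylation (Pd(OAc)2, Xantphos, CO, MeOH, Et3N) gives the methyl acrylate ester F6. Me3SnOH (1,2-dichloroethane, 80 °C) cleaves the methyl ester selectively in the presence of the tertiary butanoate and gives the acrylic acid F7. Yamaguchi lactonisation (2,4,6-trichlorobenzoyl chloride, Et3N; then DMAP, PhMe, high dilution, 80 °C) closes ring D to 19.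

**Further compounds**

F1 | step 6 | cyclic carbonate of the C2/C3 syn-diol, (2E)-N-methoxy-N-methyl-3-[5-methyl-5-(4-methylpent-3-en-1-yl)-2-oxo-1,3-dioxolan-4-yl]prop-2-enamide, C2 and C3 as in 10 | CON(C)C(=O)/C=C/[C@@H]1OC(=O)O[C@@]1(C)CCC=C(C)C
F2 | step 6 | (2E,4S,5S)-4,5-dihydroxy-N-methoxy-N,5,9-trimethyldeca-2,8-dienamide | CON(C)C(=O)/C=C/[C@H](O)[C@@](C)(O)CCC=C(C)C
F3 | step 6 | bis(trimethylsilyl) ether of F2 | CON(C)C(=O)/C=C/[C@H](O[Si](C)(C)C)[C@@](C)(O[Si](C)(C)C)CCC=C(C)C
F4 | step 6 | C9 epimer of 10, with the (4R)-2-methyl-6-oxoocta-1,7-dien-4-yloxy group | C=CC(=O)C[C@@H](CC(C)=C)O[C@@H](/C=C/C(=O)N(C)OC)[C@@](C)(O)CCC=C(C)C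
F5 | step 7 | A/B-ring hydroxy ketone, 13 without the triethylsilyl group | O=C1CC[C@@H](C(=O)N(C)OC)[C@H]3[C@@H]1[C@H](CC(C)=C)O[C@@H]3[C@@](C)(O)CCC=C(C)C
F6 | step 11 | methyl 2-substituted acrylate: 14β-[1-(methoxycarbonyl)ethenyl], C3–OH free, C11 butanoate | CCCC(=O)O[C@]1(C)CC[C@@H](C(=C)C(=O)OC)[C@H]3[C@@H]1[C@@H]1C/C(C)=C\CC[C@](C)(O)[C@H]3O1
F7 | step 11 | 2-substituted acrylic acid: 14β-(1-carboxyethenyl), C3–OH free, C11 butanoate | CCCC(=O)O[C@]1(C)CC[C@@H](C(=C)C(=O)O)[C@H]3[C@@H]1[C@@H]1C/C(C)=C\CC[C@](C)(O)[C@H]3O1
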